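The numbers in the tables are calculated for substances that don't exist.

Count turnovers first.

| flask | substrate | remark | time |
|---|---|---|---|
| eta | 0.46 M | run made earlier |  |
| gamma | 0.23 M | run made earlier |  |
| epsilon | 0.92 M | run made earlier |  |
| Sunday's | 0.46 M | a single well-mixed tank run continuously and read at steady state, 30 min in it on average |  |
| Friday's | 0.46 M | a closed flask charged with all of it at once and left for 30 min | 30 min |
| Thursday's | 0.46 M | a single well-mixed tank run continuously and read at steady state, 150 min in it on average |  |

| run | time / min | product / % | substrate / % |
|---|---|---|---|
| eta | 2.50 | 1.8 | 96.4 |
| eta | 8.00 | 8.4 | 86.8 |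
| eta | 15.0 | 15.5 | 75.5 |
| eta | 20.0 | 20.3 | 70.7 |
| eta | 30.0 | 29.5 | 56.0 |
| gamma | 1.50 | 3.0 | 97.4 |
| gamma | 5.00 | 8.1 | 88.7 |
| gamma | 8.00 | 10.8 | 83.2 |
| gamma | 12.0 | 17.8 | 77.5 |
| gamma | 20.0 | 25.7 | 64.5 |
| epsilon | 1.50 | 2.4 | 98.0 |
| epsilon | 5.00 | 1.6 | 93.5 |
| epsilon | 8.00 | 5.1 | 90.0 |
| epsilon | 12.0 | 7.5 | 84.2 |
| epsilon | 20.0 | 15.0 | 75.5 |

(each reading ± 1 percentage point)

- the stated concentrations are those of everything mixed, before any reaction; amounts are the same in each set-up
- the earlier runs were made in a closed, stirred flask
- a reading or a percentage of product counts all its forms, free or not
- a reading of substrate is of its free form alone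

- the set-up with the highest amount of product at the outlet or at the end, in percent of the substrate put in ("none" if the first two lie within 2 percentage points) (Sunday's / Friday's / Thursday's / none)
- amount of product at the outlet or at the end, in percent of the substrate put in, Sunday's
- amount of product at the outlet or at the end, in percent of the substrate put in, Friday's
- amount of product at the outlet or at the end, in percent of the substrate put in, Thursday's

The eta run made 29.5% product in 30.0 min, so at that pace it would need 102 min to make its whole charge. We call this the turnover time, and the time in the vessel divided by it the turnover count (Damköhler number). Friday's closed flask has the charge and time of the eta run, so its count is 0.295 and we expect about 29.5% product.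

Thursday's tank counts 1.47, more than one whole charge, so the plain count fails there. But a steady tank works at its outlet mixture. If the pace follows the substrate present, product over substrate at the outlet equals the count, and the product share is the count over one plus the count. That gives 59.6% for Thursday's tank and 22.8% for Sunday's.

Yet by this reckoning a tank stands thinner than its charge, and the gamma run's turnover time of 77.8 min is shorter than eta's, while the epsilon run's is 133 min. With gamma's figure the shares rise to 65.8% for Thursday's and 27.8% for Sunday's. A further doubt is that the share assumes substrate and product fill the charge, whereas the last eta reading falls short by 14.5%. Scaling the gamma shares down by that gap leaves 56.3% for Thursday's and 23.8% for Sunday's. For each tank we commit to the range between its gamma share and its scaled share, and even the low end for Thursday's tank stands above our figure for Friday's flask, so we name Thursday's.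

The forecast names Thursday's, with 26.5% for Sunday's, 30% for Friday's and 63% for Thursday's, adding “this is a long extrapolation”.

The flasks give 26.2% for Sunday's, 29.5% for Friday's and 63.0% for Thursday's, so Thursday's is best, as forecast.

    substrate → product, rate k1*[substrate]/(1 + ([substrate]/sat1)) (0.410 M, k = 4.00 × 10⁻⁴ s⁻¹)
    substrate + product ⇌ idle adduct, settled at all times (K = 3.20 M⁻¹)

Friday's flask is not at rest at 30.0 min. It holds 57.1% free substrate and 29.5% product, bound forms counted; the 26.9% idle adduct counts as two, so part of it is already inside that product figure. Left until 300 min, it reaches 96.0% product, 66 percentage points more, with 1.67% substrate left. Its count there is 2.94, above one, so the plain count can't be read as a share at that time in this flask.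

For a closed flask like Friday's but with 0.78 M substrate, placing the turnover time between eta's and epsilon's gives 124 min, so the count predicts 24.3% product. That flask gives 22.8%.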